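**Target:** 2-[(2E,5R,6E,10E)-5-hydroxy-3,7,11,15-tetramethylhexadeca-2,6,10,14-tetraen-1-yl]-6-methylbenzene-1,4-diol. The carbinol carbon C5' is R; the 6'E and 10'E olefins come from farnesal and the 2'E olefin is made in step 2.

## Retrosynthetic overview

- Aryl–C1' bond: the chain is cut off as an (E)-allyl boronate and the ring as 2-methyl-1,4-benzoquinone, made in the same flask by oxidative dearomatisation of methylhydroquinone. Carbonyl allylboration, a [3,3] shift and enolisation rebuild the arene with no protecting groups.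
- C1'–B / C2'=C3': the allyl boronate comes from 1,4-hydroboration of a 2-substituted 1,3-diene, which sets the 2'E olefin.
- C4'–C5': the dienol comes from (2E,6E)-farnesal and isoprene by asymmetric isoprenylation, which sets C5' as R.
- Rings: none is built. The benzene ring is carried in from methylhydroquinone, taken to the quinone level and re-aromatised in the last step.

Assumption: (2E,6E)-farnesal (and, for one fallback only, 1-bromo-2,5-dimethoxy-3-methylbenzene) is bought as a catalogue compound.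

## Route

**Step 1**
Reactants: 1 (2E,6E)-farnesal; 2 isoprene
Product: 6 (5R,6E,10E)-7,11,15-trimethyl-3-methylidenehexadeca-1,6,10,14-tetraen-5-ol, via isoprenylpotassium 3 (not isolated), via B-isoprenyldiisopinocampheylborane 4 (not isolated), via diisopinocampheylborinate 5 (not isolated)
Conditions: 2 (3 equiv), potassium 2,2,6,6-tetramethylpiperidide (KTMP, from TMPH, n-BuLi, KOt-Bu), THF, −78 → −50 °C; (+)-Ipc2BOMe (from (−)-α-pinene), −78 °C; BF3·OEt2; then 1, −78 °C, 4 h; NaOH, H2O2, 0 °C → rt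
Reagents that add atoms: none
Why: Brown asymmetric allylboration (isoprenylation, the prenal → ipsdienol reaction applied to its farnesyl homologue): the isoprenyl group is delivered through a chair Zimmerman–Traxler transition state in which the (−)-α-pinene-derived isopinocampheyl groups direct attack to the Re face of the enal carbonyl, which sets C5 as R, and the 1,2-addition leaves the E-enal olefin untouched.

**Step 2**
Reactants: 6 (5R,6E,10E)-dienol
Product: 9 (2E,5R,6E,10E)-3,7,11,15-tetramethyl-1-(4,4,5,5-tetramethyl-1,3,2-dioxaborolan-2-yl)hexadeca-2,6,10,14-tetraen-5-ol, via O-borylated dienol 7 (not isolated), via bis-boryl intermediate 8 (not isolated)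
Conditions: HBpin (2.3 equiv), FeCl2(L) (5 mol %; L = N-(2,6-diisopropylphenyl)-1-(pyridin-2-yl)ethanimine), Mg (10 mol %), Et2O, 23 °C, 3 h; pH 7 buffer, short SiO2 plug
Reagents that add atoms: pinacolborane, [H]B1OC(C)(C)C(C)(C)O1
Why: Iron-catalysed 1,4-hydroboration of a 2-substituted 1,3-diene (the myrcene → geranyl boronate reaction): the first equivalent of HBpin masks the OH as its borate with loss of H2, then H and boron add across the s-cis diene with H going to the methylidene carbon and boron to the vinyl terminus, which forces the new trisubstituted olefin to be E; the stereocentre is not touched and the O–B bond is hydrolysed on work-up.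

**Step 3**
Reactants: 9 (2E,5R,6E,10E)-allyl boronate; 10 methylhydroquinone (2-methylbenzene-1,4-diol)
Product: 14 2-[(2E,5R,6E,10E)-5-hydroxy-3,7,11,15-tetramethylhexadeca-2,6,10,14-tetraen-1-yl]-6-methylbenzene-1,4-diol, via 2-methyl-1,4-benzoquinone 11 (not isolated), via quinol borate 12 (not isolated), via cyclohexadienone borate 13 (not isolated)
Conditions: 10 (2.5 equiv), Ag2O, MgSO4, CH2Cl2, rt, 30 min, filter under Ar; add 9, CH2Cl2, rt → 40 °C, 16 h; aq Na2S2O4 work-up
Reagents that add atoms: none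
Why: Ag2O oxidatively dearomatises 10 to quinone 11, whose less hindered C4 carbonyl undergoes γ-selective allylboration through a closed six-membered transition state to give 12; a [3,3]-sigmatropic (Cope-type) shift to C6 transposes the allyl unit a second time, so the chain arrives linear with its 2'E olefin retained, and enolisation of 13 restores the aromatic ring (quinone allylation by 1,2-addition/[3,3] rearrangement); no stereocentre is formed and C5' is not involved.

## Compound list

1 | (2E,6E)-farnesal | CC(C)=CCC/C(C)=C/CC/C(C)=C/C=O | starting material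
2 | isoprene | C=CC(C)=C | starting material
3 | isoprenylpotassium (2-methylidenebut-3-enylpotassium) | [K+].[CH2-]C(=C)C=C | intermediate
4 | B-(2-methylidenebut-3-enyl)bis[(1S,2R,3S,5S)-isopinocampheyl]borane | C=CC(=C)CB([C@H]1C[C@H]2C[C@@H]([C@@H]1C)C2(C)C)[C@H]1C[C@H]2C[C@@H]([C@@H]1C)C2(C)C | intermediate
5 | diisopinocampheylborinate of 6 | CC(C)=CCC/C(C)=C/CC/C(C)=C/[C@H](OB([C@H]1C[C@H]2C[C@@H]([C@@H]1C)C2(C)C)[C@H]1C[C@H]2C[C@@H]([C@@H]1C)C2(C)C)CC(=C)C=C | intermediate
6 | (5R,6E,10E)-7,11,15-trimethyl-3-methylidenehexadeca-1,6,10,14-tetraen-5-ol | CC(C)=CCC/C(C)=C/CC/C(C)=C/[C@H](O)CC(=C)C=C | intermediate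
7 | O-(pinacolatoboryl) derivative of 6 | CC(C)=CCC/C(C)=C/CC/C(C)=C/[C@H](OB1OC(C)(C)C(C)(C)O1)CC(=C)C=C | intermediate
8 | O-(pinacolatoboryl) derivative of 9 (C-boryl, O-boryl) | CC(C)=CCC/C(C)=C/CC/C(C)=C/[C@H](OB1OC(C)(C)C(C)(C)O1)C/C(C)=C/CB1OC(C)(C)C(C)(C)O1 | intermediate
9 | (2E,5R,6E,10E)-3,7,11,15-tetramethyl-1-(4,4,5,5-tetramethyl-1,3,2-dioxaborolan-2-yl)hexadeca-2,6,10,14-tetraen-5-ol | CC(C)=CCC/C(C)=C/CC/C(C)=C/[C@H](O)C/C(C)=C/CB1OC(C)(C)C(C)(C)O1 | intermediate
10 | methylhydroquinone | Cc1cc(O)ccc1O | starting material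
11 | 2-methyl-1,4-benzoquinone | CC1=CC(=O)C=CC1=O | intermediate
12 | 4-[(5R,6E,10E)-5-hydroxy-3,7,11,15-tetramethylhexadeca-1,6,10,14-tetraen-3-yl]-2-methyl-4-[(pinacolatoboryl)oxy]cyclohexa-2,5-dien-1-one (mixture at the two transient centres) | CC(C)=CCC/C(C)=C/CC/C(C)=C/[C@H](O)CC(C)(C=C)C1(OB2OC(C)(C)C(C)(C)O2)C=CC(=O)C(C)=C1 | intermediate
13 | 6-[(2E,5R,6E,10E)-5-hydroxy-3,7,11,15-tetramethylhexadeca-2,6,10,14-tetraen-1-yl]-2-methyl-4-[(pinacolatoboryl)oxy]cyclohexa-2,4-dien-1-one (both C6 epimers) | CC(C)=CCC/C(C)=C/CC/C(C)=C/[C@H](O)C/C(C)=C/CC1C=C(OB2OC(C)(C)C(C)(C)O2)C=C(C)C1=O | intermediate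
14 | 2-[(2E,5R,6E,10E)-5-hydroxy-3,7,11,15-tetramethylhexadeca-2,6,10,14-tetraen-1-yl]-6-methylbenzene-1,4-diol | CC(C)=CCC/C(C)=C/CC/C(C)=C/[C@H](O)C/C(C)=C/Cc1cc(O)cc(C)c1O | target

## Step count and risks

Total steps: 3. Longest linear sequence: 3 (1 → 6 → 9 → 14).

**Most likely to fail, in order:**

**Step 3 (quinone allylboration/[3,3]).** The risks are regiochemistry and rate. Attack at the C1 carbonyl would lead to the 2,5- and 2,3-isomers, and a [3,3] shift to the methyl-bearing C2 would give a non-aromatisable ene-dione. A γ,γ-disubstituted boronate also adds slowly. The fallback sets out from 9 and fixes the regiochemistry with a pre-placed halogen instead of a dearomatised ring. An α-selective Suzuki–Miyaura sp3–sp2 coupling of 9 with 1-bromo-2,5-dimethoxy-3-methylbenzene (COc1cc(C)c(OC)c(Br)c1) is run with PdCl2(IPent)(3-chloropyridine), where IPent is 1,3-bis[2,6-di(pentan-3-yl)phenyl]imidazol-2-ylidene, and aqueous KOH in THF at 70 °C. This gives (2E,5R,6E,10E)-1-(2,5-dimethoxy-3-methylphenyl)-3,7,11,15-tetramethylhexadeca-2,6,10,14-tetraen-5-ol F1. Oxidative demethylation with (NH4)2Ce(NO3)6 in MeCN/H2O at 0 °C gives 2-[(2E,5R,6E,10E)-5-hydroxy-3,7,11,15-tetramethylhexadeca-2,6,10,14-tetraen-1-yl]-6-methyl-1,4-benzoquinone F2. Reduction with aqueous Na2S2O4 comes back to the route at 14.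

**Step 2 (iron-catalysed 1,4-hydroboration).** The risks are a wrong boron terminus, E/Z erosion, or reduction of the allylic C–O bond on this oxygenated diene. The fallback sets out from 1 and builds the 2'E olefin by syn-carbometalation of an alkyne instead. Propargylation of 1 with allenyl-B(pin) under a BINOL-derived chiral phosphoric acid (TRIP, antipode chosen for the R carbinol) gives (4R,5E,9E)-6,10,14-trimethylpentadeca-5,9,13-trien-1-yn-4-ol F3. Water-accelerated methylalumination (Me3Al, Cp2ZrCl2 cat., CH2Cl2, −20 °C), then I2, gives (1E,4R,5E,9E)-1-iodo-2,6,10,14-tetramethylpentadeca-1,5,9,13-tetraen-4-ol F4. Negishi coupling of F4 with IZnCH2B(pin) and Pd(PPh3)4 in THF comes back to the route at 9.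

**Step 1 (asymmetric isoprenylation).** The risks are polymerisation of isoprene during the KTMP metalation and an enantiomeric excess below the level known for prenal. The fallback sets out from 1 and replaces reagent control by resolution. A zinc Barbier reaction of 1 with 2-(bromomethyl)buta-1,3-diene (C=CC(=C)CBr) in THF/aq NH4Cl gives racemic (6E,10E)-7,11,15-trimethyl-3-methylidenehexadeca-1,6,10,14-tetraen-5-ol F5. Sharpless kinetic resolution of F5 (Ti(OiPr)4, L-(+)-diisopropyl tartrate, t-BuOOH, 4 Å sieves, CH2Cl2, −20 °C, about 60 % conversion because the cis-methyl lowers the rate ratio) epoxidises the S enantiomer. The unreacted R alcohol is recovered, which comes back to the route at 6.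

## Further compounds

F1 | step 3 | (2E,5R,6E,10E)-1-(2,5-dimethoxy-3-methylphenyl)-3,7,11,15-tetramethylhexadeca-2,6,10,14-tetraen-5-ol | CC(C)=CCC/C(C)=C/CC/C(C)=C/[C@H](O)C/C(C)=C/Cc1cc(OC)cc(C)c1OC
F2 | step 3 | 2-[(2E,5R,6E,10E)-5-hydroxy-3,7,11,15-tetramethylhexadeca-2,6,10,14-tetraen-1-yl]-6-methyl-1,4-benzoquinone | CC(C)=CCC/C(C)=C/CC/C(C)=C/[C@H](O)C/C(C)=C/CC1=CC(=O)C=C(C)C1=O
F3 | step 2 | (4R,5E,9E)-6,10,14-trimethylpentadeca-5,9,13-trien-1-yn-4-ol | CC(C)=CCC/C(C)=C/CC/C(C)=C/[C@H](O)CC#C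
F4 | step 2 | (1E,4R,5E,9E)-1-iodo-2,6,10,14-tetramethylpentadeca-1,5,9,13-tetraen-4-ol | CC(C)=CCC/C(C)=C/CC/C(C)=C/[C@H](O)C/C(C)=C/I
F5 | step 1 | racemic (6E,10E)-7,11,15-trimethyl-3-methylidenehexadeca-1,6,10,14-tetraen-5-ol | CC(C)=CCC/C(C)=C/CC/C(C)=C/C(O)CC(=C)C=C
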